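The route rests on cutting C4–C5 and C9–C10 of the trans-decalin (rings A and B). Its C4, C5, C10 and C9 centres show the all-anti pattern of an E,E-polyene chair–chair fold, the equatorial C4–CH2OH is the E-terminal carbon of an allylic alcohol (so a Sharpless oxirane can start the fold), and sp2 C8 can leave the fold as a ketone. One Lewis-acid step therefore closes both rings from an acyclic (S,S)-epoxide carrying the C5=C10 E-alkene and a (Z)-C8=C9 enol silane whose C9 already bears the arylmethyl arm (joined by aldol condensation of a geranylacetone-derived ketone with a salicylaldehyde). The arene is later dearomatised, epoxidised and reduced to the epoxyquinol.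

Key step: step 10

Remark on numbering: drimane numbering is used for the decalin (C1–C10, C11 = arylmethyl CH2, C12 = methyl on C8). Primes denote the six-membered ring made from the arene: C1′ is bonded to C11, C3′ carries OMe (later the ketal, then C=O), C4′ carries CH2OH, C6′ carries the phenol oxygen. Ar = 5-methoxy-2-(triisopropylsilyloxy)-4-[(triisopropylsilyloxy)methyl]phenyl.

Assumption: L-(+)-DIPT is taken as the tartrate that sends the peroxide of step 17 to the C2′ Si face. The tartrate is a reagent choice, so D-(−)-DIPT replaces it in the same step if a first run shows the opposite sense.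

Step 1
Reactants: 1 (E)-geranylacetone
Product: 2 (5E,9E)-11-hydroxy-6,10-dimethylundeca-5,9-dien-2-one
Conditions: SeO2 (cat.), t-BuOOH, salicylic acid (cat.), CH2Cl2, 0 °C → rt, stopped at partial conversion
Reagents that add atoms: tert-butyl hydroperoxide, CC(C)(C)OO (oxygen source, relayed by catalytic SeO2, O=[Se]=O)
Why: Riley-type SeO2/t-BuOOH allylic oxidation (ene reaction, then [2,3]-shift) should attack the E-methyl of the terminal trisubstituted alkene and give the E-allylic alcohol, while the methyl ketone is not α-oxidised at room temperature with catalytic selenium.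

Step 2
Reactants: 2 (5E,9E)-11-hydroxy-6,10-dimethylundeca-5,9-dien-2-one
Product: 3 (5E)-8-[(2S,3S)-3-(hydroxymethyl)-3-methyloxiran-2-yl]-6-methyloct-5-en-2-one
Conditions: Ti(OiPr)4 (cat.), L-(+)-DET (cat.), t-BuOOH, 4 Å MS, CH2Cl2, −20 °C
Reagents that add atoms: tert-butyl hydroperoxide, CC(C)(C)OO
Why: Katsuki–Sharpless asymmetric epoxidation; the Ti/L-(+)-tartrate complex binds the allylic alcohol and delivers oxygen to the face that gives the (2S,3S)-oxirane of an E-2-methylalk-2-en-1-ol, which sets both oxirane centres and leaves the isolated alkene and the ketone alone.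

Step 3
Reactants: 3 the (2S,3S)-epoxy alcohol
Product: 4 (5E)-8-[(2S,3S)-3-(tert-butyldimethylsilyloxymethyl)-3-methyloxiran-2-yl]-6-methyloct-5-en-2-one
Conditions: TBSCl, imidazole, DMF, 0 °C → rt
Reagents that add atoms: tert-butyldimethylsilyl chloride, CC(C)(C)[Si](C)(C)Cl
Why: Standard silylation of the primary alcohol gives an ether that tolerates LDA, MeAlCl2 at −78 °C and radical conditions and does not participate as a neighbouring group in step 10.

Step 4
Reactants: 5 2,5-dimethoxyterephthalaldehyde
Product: 6 2-hydroxy-5-methoxyterephthalaldehyde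
Conditions: BCl3 (1.05 equiv), CH2Cl2, −78 → 0 °C; then H2O
Reagents that add atoms: none
Why: Chelation-controlled ortho-demethylation: BCl3 bridges a formyl oxygen and its ortho methoxy group and chloride removes the methyl, and one equivalent should stop at mono-cleavage because the first boron chelate lowers the basicity of the second site.

Step 5
Reactants: 6 2-hydroxy-5-methoxyterephthalaldehyde
Product: 7 2-hydroxy-4-(hydroxymethyl)-5-methoxybenzaldehyde
Conditions: NaBH4 (0.3 equiv), aq. NaOH (1.1 equiv), MeOH, 0 °C; then dilute HCl to pH 5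
Reagents that add atoms: none
Why: Chemoselective borohydride reduction: in base the phenoxide turns its ortho formyl group into a vinylogous carboxylate, so hydride should take the other formyl group, which is meta to O− and para to a carbonyl.

Step 6
Reactants: 7 2-hydroxy-4-(hydroxymethyl)-5-methoxybenzaldehyde
Product: 8 5-methoxy-2-(triisopropylsilyloxy)-4-[(triisopropylsilyloxy)methyl]benzaldehyde (ArCHO)
Conditions: TIPSCl (2.4 equiv), imidazole, DMAP (cat.), DMF, rt
Reagents that add atoms: triisopropylsilyl chloride, CC(C)[Si](Cl)(C(C)C)C(C)C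
Why: One silylation covers phenol and primary alcohol; TIPS is chosen over TBS so that the aryl silyl group does not migrate to the aldolate oxygen in step 7 and withstands the Lewis acid of step 10.

Step 7
Reactants: 4 the silyl-protected epoxy methyl ketone; 8 ArCHO
Product: 10 β-hydroxy ketone ArCH(OH)–CH2–C(=O)–chain (C9–C11 bond formed, both C11 epimers), via lithium enolate of 4 at the methyl terminus 9 (not isolated)
Conditions: LDA (1.05 equiv), THF, −78 °C, 4 added slowly; then 8, −78 °C; AcOH quench at −78 °C
Reagents that add atoms: none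
Why: Directed aldol addition: LDA at −78 °C deprotonates the methyl group (C9) kinetically and not C7, the enolate adds to the non-enolisable aldehyde, and the cold acidic quench forestalls retro-aldol and silyl migration; the carbinol configuration does not matter.

Step 8
Reactants: 10 the β-hydroxy ketone
Product: 12 (E)-aryl enone ArCH=CH–C(=O)–CH2CH2–CH=C(CH3)–CH2CH2–[(2S,3S)-oxirane with CH3 and CH2OTBS], via C11 mesylate of 10 11 (not isolated)
Conditions: MsCl, Et3N (excess), CH2Cl2, 0 °C → rt
Reagents that add atoms: none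
Why: Mesylation and E1cB elimination of the β-mesyloxy ketone should give the conjugated E-enone and erase the C11 carbinol centre.

Step 9
Reactants: 12 the (E)-aryl enone
Product: 13 (Z)-triethylsilyl enol ether (C8–OSiEt3, C8=C9, C11H2Ar)
Conditions: RhH(PPh3)4 (1 mol %), Et3SiH (1.3 equiv), toluene, 50 °C; filtration through Et3N-deactivated silica
Reagents that add atoms: triethylsilane, CC[SiH](CC)CC
Why: Rhodium-hydride-catalysed 1,4-hydrosilylation puts silicon on oxygen and hydrogen on C11 through the s-cis enone, so the enol silane can form only towards C9 and with Z geometry (O and C11 cis); the trisubstituted alkene, oxirane and silyl ethers are inert to these conditions.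

Step 10
Reactants: 13 the (Z)-enol silane
Product: 14 3β-hydroxy-8-oxo trans-decalin: 4α-CH2OTBS, 4β-CH3, 5α-H, 10β-CH3, 9β-CH2Ar (9α-H)
Conditions: MeAlCl2 (2.5 equiv), CH2Cl2, −78 °C; then aq. NaHCO3/Rochelle salt
Reagents that add atoms: none
Why: MeAlCl2 binds the oxirane oxygen and weakens the tertiary C4–O bond, the C5=C10 alkene attacks C4 anti to the departing oxygen, C9 of the enol silane takes the charge arriving at C10, and the silyloxocarbenium ion gives up Et3Si+ to leave the C8 ketone. The closest known reaction type is the Lewis-acid epoxide-initiated cation–olefin polycyclisation terminated by a silyl enol ether, which is also known with initiators made from 2,3-epoxy alcohols. Ring A closes 6-endo-trig at the alkene with endo opening of the oxirane at its tertiary carbon, and ring B closes 6-endo-trig at the enol silane. C4 is set by inversion at the (S,S)-oxirane (CH2OSi equatorial, CH3 axial, C3–O equatorial), C5 and C10 by anti addition across the E-alkene in a chair–chair fold (H5 anti to the C10 methyl), and C9 by the Z enol-silane geometry, which places C11 equatorial and is backed by epimerisability next to the ketone. The step needs a single chair–chair fold in one absolute sense and a terminator faster than the arene or any oxygen nucleophile: the single oxirane enantiomer leaves one face of C4 open, and the enol silane quenches C10 irreversibly and regiospecifically, so neither alkene isomers nor a long-lived cation should arise.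

Step 11
Reactants: 14 the 3β-hydroxy-8-oxo decalin
Product: 15 3β-O-(imidazol-1-ylthiocarbonyl) derivative of 14
Conditions: 1,1′-thiocarbonyldiimidazole, DMAP (cat.), toluene, 80 °C
Reagents that add atoms: 1,1′-thiocarbonyldiimidazole, S=C(n1ccnc1)n1ccnc1
Why: Neutral thioacylation of the equatorial secondary alcohol avoids the enolate chemistry that NaH/CS2 would start at the C8 ketone, and leaves the silyl ethers untouched.

Step 12
Reactants: 15 the thiocarbonylimidazolide
Product: 16 3-deoxy-8-oxo decalin (4α-CH2OTBS, 9β-CH2Ar)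
Conditions: Bu3SnH, AIBN (cat.), toluene, 100 °C
Reagents that add atoms: none
Why: Barton–McCombie deoxygenation: the stannyl radical adds to C=S, β-scission gives the secondary C3 radical, which takes hydrogen from Sn–H; no alkene is present yet, so the radical cannot cyclise.

Step 13
Reactants: 16 the 3-deoxy decalone
Product: 18 Δ7-enol triflate (8-trifluoromethanesulfonyloxy-7-ene), via potassium Δ7-enolate of 16 17 (not isolated)
Conditions: KHMDS, THF, −78 °C; then PhNTf2, −78 → 0 °C
Reagents that add atoms: N-phenylbis(trifluoromethanesulfonimide), O=S(=O)(N(c1ccccc1)S(=O)(=O)C(F)(F)F)C(F)(F)F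
Why: Kinetic deprotonation takes the accessible C7 hydrogens and not the tertiary C9–H wedged between quaternary C10 and the arylmethyl arm, and O-sulfonylation fixes the double bond at C7=C8 without touching C9.

Step 14
Reactants: 18 the Δ7-enol triflate
Product: 19 tris-silylated drim-7-en-11-yl arene (C8–CH3, C7=C8)
Conditions: MeMgBr, Fe(acac)3 (5 mol %), THF/NMP, −30 → 0 °C
Reagents that add atoms: methylmagnesium bromide, C[Mg]Br
Why: Iron-catalysed Kumada-type coupling of an alkenyl triflate replaces OTf by CH3 with the alkene position retained; the silyl ethers are inert to the Grignard reagent at or below 0 °C.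

Step 15
Reactants: 19 the tris-silyl ether
Product: 20 free 4-methoxyphenol diol (C6′–OH, C3′–OMe, C4′–CH2OH, decalin C4–CH2OH)
Conditions: TBAF (5 equiv), THF, rt → 45 °C, argon; aq. NH4Cl
Reagents that add atoms: none
Why: Fluoride cleaves the aryl and both primary silyl ethers (the neopentyl TBS ether last); exclusion of air protects the electron-rich phenoxide.

Step 16
Reactants: 20 the phenol diol
Product: 21 quinone monoketal (C6′=O, C3′(OMe)2, C1′=C2′ and C4′=C5′)
Conditions: PhI(OAc)2 (1.1 equiv), MeOH, 0 °C
Reagents that add atoms: methanol, CO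
Why: Iodine(III) oxidative dearomatisation of a para-methoxyphenol: the aryloxy-iodane collapses to a cation stabilised by the methoxy group and methanol adds at C3′; primary alcohols and the trisubstituted alkene are inert to this reagent at 0 °C.

Step 17
Reactants: 21 the quinone monoketal
Product: 22 (1′R,2′S)-1′,2′-epoxy ketone monoketal
Conditions: Ph3COOH, NaHMDS, L-(+)-DIPT, 4 Å MS, toluene, −65 °C; aq. NH4Cl
Reagents that add atoms: trityl hydroperoxide, OOC(c1ccccc1)(c1ccccc1)c1ccccc1
Why: Tartrate-mediated Weitz–Scheffer epoxidation of a quinone monoketal: the alkoxide of the C4′ hydroxymethyl group anchors the tartrate–peroxide complex, the peroxide adds to the unsubstituted β-carbon C2′ and the enolate closes on oxygen at C1′, so both centres are set together under reagent control, while the β-substituted C4′=C5′ bond and the isolated C7=C8 alkene do not react with a nucleophilic oxidant.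

Step 18
Reactants: 22 the epoxy ketone monoketal
Product: 23 (6′R)-epoxy alcohol monoketal (C6′–OH anti to the oxirane oxygen)
Conditions: DIBAL-H (4 equiv), THF, −78 °C; Rochelle salt
Reagents that add atoms: none
Why: 1,2-Reduction in which hydride should reach C6′ from the oxirane face (aluminium coordinates the oxirane oxygen, and the C11 methylene with its decalin shields the other face), giving the alcohol anti to the oxirane; ketal and oxirane are inert at −78 °C.

Step 19
Reactants: 23 the epoxy alcohol monoketal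
Product: 24 Epoxypholamin A, (4R,5R,9S,10R,1′S,2′S,6′R)
Conditions: PPTS (cat.), acetone/H2O (9:1), rt
Reagents that add atoms: water, O
Why: Mild acid hydrolysis of the dimethyl ketal through the allylic oxocarbenium ion gives the C3′ enone; the oxirane (deactivated by the adjacent carbonyl), the C6′ alcohol and the C7=C8 alkene should survive this weak acid.

Compound list
1 | (E)-geranylacetone | CC(=O)CC/C=C(C)/CCC=C(C)C | starting material
2 | (5E,9E)-11-hydroxy-6,10-dimethylundeca-5,9-dien-2-one | CC(=O)CC/C=C(C)/CC/C=C(C)/CO | intermediate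
3 | (5E)-8-[(2S,3S)-3-(hydroxymethyl)-3-methyloxiran-2-yl]-6-methyloct-5-en-2-one | CC(=O)CC/C=C(C)/CC[C@@H]1O[C@@]1(C)CO | intermediate
4 | TBS ether of 3 | CC(=O)CC/C=C(C)/CC[C@@H]1O[C@@]1(C)CO[Si](C)(C)C(C)(C)C | intermediate
5 | 2,5-dimethoxyterephthalaldehyde | O=Cc1cc(OC)c(C=O)cc1OC | starting material
6 | 2-hydroxy-5-methoxyterephthalaldehyde | O=Cc1cc(OC)c(C=O)cc1O | intermediate
7 | 2-hydroxy-4-(hydroxymethyl)-5-methoxybenzaldehyde | O=Cc1cc(OC)c(CO)cc1O | intermediate
8 | 5-methoxy-2-(triisopropylsilyloxy)-4-[(triisopropylsilyloxy)methyl]benzaldehyde | O=Cc1cc(OC)c(CO[Si](C(C)C)(C(C)C)C(C)C)cc1O[Si](C(C)C)(C(C)C)C(C)C | intermediate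
9 | lithium enolate of 4 at the methyl terminus | [Li+].C=C([O-])CC/C=C(C)/CC[C@@H]1O[C@@]1(C)CO[Si](C)(C)C(C)(C)C | intermediate
10 | aldol adduct (β-hydroxy ketone, C11 epimers) | O=C(CC(O)c1cc(OC)c(CO[Si](C(C)C)(C(C)C)C(C)C)cc1O[Si](C(C)C)(C(C)C)C(C)C)CC/C=C(C)/CC[C@@H]1O[C@@]1(C)CO[Si](C)(C)C(C)(C)C | intermediate
11 | C11 mesylate of 10 | O=C(CC(OS(C)(=O)=O)c1cc(OC)c(CO[Si](C(C)C)(C(C)C)C(C)C)cc1O[Si](C(C)C)(C(C)C)C(C)C)CC/C=C(C)/CC[C@@H]1O[C@@]1(C)CO[Si](C)(C)C(C)(C)C | intermediate
12 | (E)-aryl enone with the full carbon chain | O=C(/C=C/c1cc(OC)c(CO[Si](C(C)C)(C(C)C)C(C)C)cc1O[Si](C(C)C)(C(C)C)C(C)C)CC/C=C(C)/CC[C@@H]1O[C@@]1(C)CO[Si](C)(C)C(C)(C)C | intermediate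
13 | (Z)-triethylsilyl enol ether (C8=C9) | CC[Si](CC)(CC)O/C(CC/C=C(C)/CC[C@@H]1O[C@@]1(C)CO[Si](C)(C)C(C)(C)C)=C\Cc1cc(OC)c(CO[Si](C(C)C)(C(C)C)C(C)C)cc1O[Si](C(C)C)(C(C)C)C(C)C | intermediate
14 | 3β-hydroxy-8-oxo trans-decalin, 4α-CH2OTBS, 9β-CH2Ar | O=C1CC[C@H]2[C@](C)(CO[Si](C)(C)C(C)(C)C)[C@@H](O)CC[C@]2(C)[C@H]1Cc1cc(OC)c(CO[Si](C(C)C)(C(C)C)C(C)C)cc1O[Si](C(C)C)(C(C)C)C(C)C | intermediate
15 | 3β-O-(imidazol-1-ylthiocarbonyl) derivative of 14 | O=C1CC[C@H]2[C@](C)(CO[Si](C)(C)C(C)(C)C)[C@@H](OC(=S)n3ccnc3)CC[C@]2(C)[C@H]1Cc1cc(OC)c(CO[Si](C(C)C)(C(C)C)C(C)C)cc1O[Si](C(C)C)(C(C)C)C(C)C | intermediate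
16 | 3-deoxy-8-oxo decalin | O=C1CC[C@H]2[C@](C)(CO[Si](C)(C)C(C)(C)C)CCC[C@]2(C)[C@H]1Cc1cc(OC)c(CO[Si](C(C)C)(C(C)C)C(C)C)cc1O[Si](C(C)C)(C(C)C)C(C)C | intermediate
17 | potassium Δ7-enolate of 16 | [K+].[O-]C1=CC[C@H]2[C@](C)(CO[Si](C)(C)C(C)(C)C)CCC[C@]2(C)[C@H]1Cc1cc(OC)c(CO[Si](C(C)C)(C(C)C)C(C)C)cc1O[Si](C(C)C)(C(C)C)C(C)C | intermediate
18 | Δ7-enol triflate | O=S(=O)(OC1=CC[C@H]2[C@](C)(CO[Si](C)(C)C(C)(C)C)CCC[C@]2(C)[C@H]1Cc1cc(OC)c(CO[Si](C(C)C)(C(C)C)C(C)C)cc1O[Si](C(C)C)(C(C)C)C(C)C)C(F)(F)F | intermediate
19 | tris-silylated drim-7-en-11-yl arene | CC1=CC[C@H]2[C@](C)(CO[Si](C)(C)C(C)(C)C)CCC[C@]2(C)[C@H]1Cc1cc(OC)c(CO[Si](C(C)C)(C(C)C)C(C)C)cc1O[Si](C(C)C)(C(C)C)C(C)C | intermediate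
20 | free 4-methoxyphenol diol | CC1=CC[C@H]2[C@](C)(CO)CCC[C@]2(C)[C@H]1Cc1cc(OC)c(CO)cc1O | intermediate
21 | quinone monoketal (C6′ ketone, C3′ dimethyl ketal) | CC1=CC[C@H]2[C@](C)(CO)CCC[C@]2(C)[C@H]1CC1=CC(OC)(OC)C(CO)=CC1=O | intermediate
22 | (1′R,2′S)-epoxy ketone monoketal | CC1=CC[C@H]2[C@](C)(CO)CCC[C@]2(C)[C@H]1C[C@@]12O[C@@H]1C(OC)(OC)C(CO)=CC2=O | intermediate
23 | (6′R)-epoxy alcohol monoketal | CC1=CC[C@H]2[C@](C)(CO)CCC[C@]2(C)[C@H]1C[C@@]12O[C@@H]1C(OC)(OC)C(CO)=C[C@H]2O | intermediate
24 | Epoxypholamin A | CC1=CC[C@H]2[C@](C)(CO)CCC[C@]2(C)[C@H]1C[C@@]12O[C@@H]1C(=O)C(CO)=C[C@H]2O | target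

Total step count: 19. Longest linear sequence: 16 steps (steps 1–3 and 7–19 from 1; the arene branch, steps 4–6 from 5, is equally long up to the junction).

Steps most likely to fail

Step 10. The oxirane, slowed by the electron-withdrawing CH2OSi group, may ionise more slowly than the Lewis acid strips the enol silane, or the cascade may stop after ring A or divert by hydride shift at C3. The fallback replaces the cationic cascade by a radical one and runs from 12 back to 14. Conjugate reduction of 12 with L-Selectride at −78 °C and trapping of the Z-enolate with PhNTf2 should give the (Z)-enol triflate F1. Negishi coupling (MeZnCl, Pd(PPh3)4) then replaces OTf by CH3 with retention to give the E-trisubstituted alkene F2. Titanocene(III) chloride (Cp2TiCl2, Mn, THF) opens the oxirane homolytically at C4; the radical cyclises 6-endo twice and ends by β-hydride elimination as the 3β-hydroxy 8(12)-exocyclic alkene F3. Lemieux–Johnson cleavage (OsO4 cat., NaIO4, 2,6-lutidine) of the methylene gives the C8 ketone, which is 14. In this variant C4 is set by the chair transition state (larger CH2OSi equatorial) and not by inversion, so a C4 epimer may have to be separated at F3, and the C8 methyl is reinstalled by steps 13–14.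

Step 17. Facial selectivity may be poor if the remote decalin or the second, spectator alkoxide disturbs the tartrate chelate, and attack at C4′=C5′ may compete. The fallback uses ion-pair catalysis on a substrate without free hydroxyl groups and runs from 19 back to 22. One equivalent of TBAF at −20 °C should cleave only the aryl silyl ether of 19 and give the bis-silylated phenol F4. PhI(OAc)2 in MeOH gives the bis-silylated quinone monoketal F5. Weitz–Scheffer epoxidation under chiral phase-transfer catalysis (N-benzylcinchonidinium-type salt or its pseudo-enantiomer, t-BuOOH, aq. NaOH, toluene, 0 °C) gives the bis-silylated epoxy ketone F6; a minor diastereomer is separable because the decalin is a single enantiomer. TBAF/AcOH removes both silyl groups and returns 22.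

Step 7. The lithium aldolate may take the ortho silyl group (O-to-O silyl migration) or revert by retro-aldol before the quench. The fallback replaces aldol addition and dehydration by an olefination, runs from 4 back to 12 and makes step 8 unnecessary. The kinetic lithium enolate of 4 is C-phosphinylated with ClP(OEt)2 and the phosphonite is oxidised (air, then H2O2) to the β-ketophosphonate F7. Horner–Wadsworth–Emmons reaction of F7 with 8 under Masamune–Roush conditions (LiCl, DBU, MeCN) should give the E-enone 12 directly, with no alkoxide next to the silyloxy group.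

Further compounds
F1 | step 10 | (Z)-enol triflate from conjugate reduction of 12 | O=S(=O)(O/C(CC/C=C(C)/CC[C@@H]1O[C@@]1(C)CO[Si](C)(C)C(C)(C)C)=C\Cc1cc(OC)c(CO[Si](C(C)C)(C(C)C)C(C)C)cc1O[Si](C(C)C)(C(C)C)C(C)C)C(F)(F)F
F2 | step 10 | E-trisubstituted alkene (C8–CH3, C8=C9) with the (S,S)-oxirane | C/C(CC/C=C(C)/CC[C@@H]1O[C@@]1(C)CO[Si](C)(C)C(C)(C)C)=C\Cc1cc(OC)c(CO[Si](C(C)C)(C(C)C)C(C)C)cc1O[Si](C(C)C)(C(C)C)C(C)C
F3 | step 10 | 3β-hydroxy 8(12)-exocyclic alkene, 4α-CH2OTBS, 9β-CH2Ar | C=C1CC[C@H]2[C@](C)(CO[Si](C)(C)C(C)(C)C)[C@@H](O)CC[C@]2(C)[C@H]1Cc1cc(OC)c(CO[Si](C(C)C)(C(C)C)C(C)C)cc1O[Si](C(C)C)(C(C)C)C(C)C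
F4 | step 17 | bis-silylated phenol (free C6′–OH) | CC1=CC[C@H]2[C@](C)(CO[Si](C)(C)C(C)(C)C)CCC[C@]2(C)[C@H]1Cc1cc(OC)c(CO[Si](C(C)C)(C(C)C)C(C)C)cc1O
F5 | step 17 | bis-silylated quinone monoketal | CC1=CC[C@H]2[C@](C)(CO[Si](C)(C)C(C)(C)C)CCC[C@]2(C)[C@H]1CC1=CC(OC)(OC)C(CO[Si](C(C)C)(C(C)C)C(C)C)=CC1=O
F6 | step 17 | bis-silylated (1′R,2′S)-epoxy ketone monoketal | CC1=CC[C@H]2[C@](C)(CO[Si](C)(C)C(C)(C)C)CCC[C@]2(C)[C@H]1C[C@@]12O[C@@H]1C(OC)(OC)C(CO[Si](C(C)C)(C(C)C)C(C)C)=CC2=O
F7 | step 7 | β-ketophosphonate of 4 (diethyl phosphonate on C9) | CCOP(=O)(OCC)CC(=O)CC/C=C(C)/CC[C@@H]1O[C@@]1(C)CO[Si](C)(C)C(C)(C)C
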